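**Strategy.** The seven-membered ring (C5–C6–C7–C8–C9–C10–C11, longipinane numbering) is closed last, by the C5–C6 bond. The precursor is a bicyclo[3.1.1]heptanone, made by an intramolecular ketene [2+2] cycloaddition that builds cyclobutane and six-membered ring together; its cyclobutanone carbon C5, as a sulfonylhydrazone, lies 1,3 across the four-membered ring from quaternary C10, which carries a (Z)-alkenyl chain ending in a silyloxy-substituted isopropenyl group. Hydrogen-atom transfer to that alkene gives the tertiary C6 radical, which adds 7-exo to C5=N; loss of sulfinate and N2 leaves C5–H. One operation thus forms the ring, the gem-dimethyl carbon and the C5 stereocentre, while the C7 ether later directs the 8,9-diol.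

Key step: step 12

Numbering: longipinane numbering is used for the target and for all bicyclic and tricyclic intermediates: C1 ketone carbon, C2=C3 (CH3 on C3), C4 and C11 bridgehead CH, C5 cyclobutane CH, C6 C(CH3)2, C7 and C8 ester-bearing CH, C9 CHOH, C10 quaternary C–CH3. The cyclobutane is C4–C5–C11–C10, the six-membered ring C1–C2–C3–C4–C10–C11, the seven-membered ring C5–C6–C7–C8–C9–C10–C11. Acyclic compounds carry their own chain numbers in their names.

Assumption: the catalyst enantiomers named in steps 1, 5 and 7 are those expected to give the configurations drawn. The centres made in steps 5 and 7 (future C1 and C3) only relay chirality in step 9 and become trigonal in step 14, so the antipodal catalysts would be used there if the cycloaddition favoured the other face.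

Step 1
Reactants: 1 (E)-3-methylpent-2-en-4-yn-1-ol; 2 methacrolein
Product: 3 (2E,6S)-3,7-dimethylocta-2,7-dien-4-yne-1,6-diol
Conditions: ZnMe2 (excess), (R,R)-ProPhenol (cat.), Ph3PO (cat.), toluene, 0 °C; aq. NH4Cl
Reagents that add atoms: none
Why: Catalytic asymmetric alkynylzinc addition to an aldehyde, in which the chiral dinuclear zinc catalyst delivers the acetylide to one face of methacrolein and so sets the future C7 carbinol (6S), the allylic hydroxyl of 1 being carried as its zinc alkoxide.

Step 2
Reactants: 3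
Product: 4 (2E,6S)-6-hydroxy-3,7-dimethylocta-2,7-dien-4-ynal
Conditions: TEMPO (cat.), PhI(OAc)2, CH2Cl2, rt
Reagents that add atoms: none
Why: The TEMPO/PhI(OAc)2 oxidation is selective for the primary allylic alcohol over the secondary one and leaves the enyne and its E geometry untouched.

Step 3
Reactants: 4
Product: 5 (2E,6S)-6-(tert-butyldimethylsilyloxy)-3,7-dimethylocta-2,7-dien-4-ynal
Conditions: TBSCl, imidazole, DMF, 0 °C to rt
Reagents that add atoms: tert-butyldimethylsilyl chloride, CC(C)(C)[Si](C)(C)Cl
Why: Imidazole-mediated silylation protects the only hydroxyl; the enal is inert under these conditions.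

Step 4
Reactants: 6 methyl 3-methylbut-2-enoate
Product: 7 tert-butyl(1-methoxy-3-methylbuta-1,3-dienyloxy)dimethylsilane
Conditions: LDA, THF/DMPU, −78 °C; TBSCl
Reagents that add atoms: tert-butyldimethylsilyl chloride, CC(C)(C)[Si](C)(C)Cl
Why: γ-Deprotonation of the senecioate and O-silylation give the silyl dienolate needed for the vinylogous aldol reaction.

Step 5
Reactants: 5; 7
Product: 8 methyl (2E,5S,6E,10S)-10-(tert-butyldimethylsilyloxy)-5-hydroxy-3,7,11-trimethyldodeca-2,6,11-trien-8-ynoate
Conditions: SiCl4, (S,S)-binaphthyldiamine-derived bisphosphoramide (cat.), i-Pr2NEt (cat.), CH2Cl2, −78 °C; aq. NaHCO3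
Reagents that add atoms: none
Why: Vinylogous Mukaiyama aldol reaction, in which the chiral Lewis base–trichlorosilyl cation activates the enynal and the dienolate attacks through its γ-carbon on one aldehyde face, setting the future C1 carbinol (5S) with an E enoate; the remote 10S centre does not interfere.

Step 6
Reactants: 8
Product: 9 methyl (2E,5S,6E,10S)-10-(tert-butyldimethylsilyloxy)-3,7,11-trimethyl-5-(triethylsilyloxy)dodeca-2,6,11-trien-8-ynoate
Conditions: TESCl, imidazole, CH2Cl2, 0 °C
Reagents that add atoms: chlorotriethylsilane, CC[Si](CC)(CC)Cl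
Why: Standard silylation; the triethylsilyl group is chosen so that it can later be removed in the presence of the tert-butyldimethylsilyl ether.

Step 7
Reactants: 9
Product: 10 methyl (3R,5S,6E,10S)-10-(tert-butyldimethylsilyloxy)-3,7,11-trimethyl-5-(triethylsilyloxy)dodeca-6,11-dien-8-ynoate
Conditions: Cu(OAc)2 (cat.), (S)-p-tol-BINAP (cat.), (EtO)2MeSiH, t-BuOH, toluene, 0 °C to rt
Reagents that add atoms: none
Why: Copper hydride-catalysed asymmetric conjugate reduction, in which the ligated copper hydride adds to the β-carbon of the E enoate from the face set by the ligand to give the 3R methyl centre (future C3) and leaves the unactivated enyne and isopropenyl group alone.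

Step 8
Reactants: 10
Product: 11 (3R,5S,6E,10S)-10-(tert-butyldimethylsilyloxy)-3,7,11-trimethyl-5-(triethylsilyloxy)dodeca-6,11-dien-8-ynoic acid
Conditions: LiOH, THF/MeOH/H2O, rt; then 1 M HCl to pH 4, 0 °C
Reagents that add atoms: lithium hydroxide, [Li+].[OH-]
Why: Saponification of the methyl ester; both silyl ethers survive LiOH at room temperature and the brief, mild acidification.

Step 9
Reactants: 11
Product: 14 (1R,2R,4S,5R,7R)-7-[(3S)-3-(tert-butyldimethylsilyloxy)-4-methylpent-4-en-1-ynyl]-2,7-dimethyl-4-(triethylsilyloxy)bicyclo[3.1.1]heptan-6-one, via acid chloride 12 (not isolated), via alkylketene 13 (not isolated)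
Conditions: Me2C=C(Cl)NMe2, CH2Cl2, 0 °C to rt; then slow addition to Et3N, toluene, 110 °C (high dilution)
Reagents that add atoms: none
Why: Intramolecular ketene–alkene [2+2] cycloaddition: the ketene carbonyl carbon (future C5) bonds to the less substituted alkene carbon (C11) and its α-carbon (C4) to C10, closing cyclobutane and six-membered ring in the bridged sense; the E alkene places the C10 methyl syn to the C1–C3 bridge and the alkynyl chain anti, and allylic strain keeps the C1 silyloxy group (and the C3 methyl) away from the quaternary bridge, so this centre sets the absolute configuration of C4, C10 and C11.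

Step 10
Reactants: 14
Product: 15 (1R,2R,4S,5R,7R)-7-[(1Z,3R)-3-(tert-butyldimethylsilyloxy)-4-methylpenta-1,4-dienyl]-2,7-dimethyl-4-(triethylsilyloxy)bicyclo[3.1.1]heptan-6-one
Conditions: H2 (1 atm), Pd/CaCO3 poisoned with Pb(OAc)2 (Lindlar catalyst), quinoline, EtOAc, rt
Reagents that add atoms: none
Why: Lindlar semihydrogenation adds H2 syn to the alkyne and gives the Z alkene (future C8=C9) that the ring closure needs, while the 1,1-disubstituted alkene and the ketone are not reduced.

Step 11
Reactants: 15
Product: 16 2,4,6-trimethylbenzenesulfonylhydrazone of ketone 15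
Conditions: MesSO2NHNH2, THF, rt
Reagents that add atoms: 2,4,6-trimethylbenzenesulfonohydrazide, Cc1cc(C)c(S(=O)(=O)NN)c(C)c1
Why: Condensation of the strained, non-enolisable cyclobutanone (the only carbonyl present) with the sulfonyl hydrazide gives the hydrazone that serves as the radical acceptor.

Step 12
Reactants: 16
Product: 18 7-(tert-butyldimethylsilyloxy)-1-(triethylsilyloxy)longipin-8-ene, via cyclised sulfonyl hydrazide 17 (not isolated)
Conditions: Fe(acac)3 (cat.), PhSiH3, THF/EtOH, 60 °C, high dilution; then MeOH, 65 °C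
Reagents that add atoms: none
Why: Proposed new method: an iron hydride formed from Fe(acac)3 and PhSiH3 transfers a hydrogen atom to the 1,1-disubstituted alkene, which creates the second methyl group and a nucleophilic tertiary radical at C6; this radical adds to the electron-poor C5=N carbon of the sulfonylhydrazone, and the hydrazide so formed loses mesitylenesulfinate and then N2 to leave C5–H. The closest known reaction types are the iron-catalysed reductive coupling of olefins with sulfonylhydrazones (hydromethylation with the formaldehyde hydrazone), hydrogen-atom-transfer alkene–hydrazone cyclisations to five- and six-membered rings, and radical cyclisations onto N-aziridinylimines; new here are the ketone-derived acceptor on a cyclobutane and the ring size. The seven-membered ring closes in the 7-exo-trig mode, helped by the Z C8=C9 alkene and the rigid cyclobutane, which hold C6 near C5. The only new stereocentre, C5, is controlled by C10: the chain sits on the cyclobutane face anti to the C1–C3 bridge, so C6 can bond only to that face and hydrogen ends up syn to the bridge, while C6 is not stereogenic and C7 is untouched. The step needs hydrogen-atom transfer to the 1,1-disubstituted alkene only (the cis-disubstituted alkene reacts far more slowly and the six-membered ring carries no alkene) and a cyclisation faster than reduction of the radical or its 3-exo closure onto C8, which high dilution and the preorganised chain should secure.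

Step 13
Reactants: 18
Product: 19 7-(tert-butyldimethylsilyloxy)longipin-8-en-1-ol
Conditions: PPTS (cat.), MeOH, 0 °C to rt
Reagents that add atoms: none
Why: Acid-catalysed methanolysis removes the more labile triethylsilyl ether at C1 while the neopentylic tert-butyldimethylsilyl ether at C7 stays.

Step 14
Reactants: 19
Product: 20 7-(tert-butyldimethylsilyloxy)longipina-2,8-dien-1-one
Conditions: IBX (excess), DMSO/fluorobenzene, 70 °C
Reagents that add atoms: none
Why: IBX oxidises the C1 alcohol to the ketone and then dehydrogenates it through its enol, which can form only toward C2 because C11 is a bridgehead, to the C2=C3 enone; this erases the relay centres C1 and C3.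

Step 15
Reactants: 20
Product: 21 7-(tert-butyldimethylsilyloxy)-8,9-dihydroxylongipin-2-en-1-one
Conditions: OsO4 (cat.), NMO, acetone/H2O, rt
Reagents that add atoms: N-methylmorpholine N-oxide, C[N+]1([O-])CCOCC1; water, O
Why: Catalytic OsO4 dihydroxylation of the cis C8=C9 alkene takes place anti to the allylic C7 silyloxy group, which sets C8 and C9 with both hydroxyls cis to each other and trans to O7; the electron-poor, trisubstituted C2=C3 enone is not attacked.

Step 16
Reactants: 21
Product: 22 7-(tert-butyldimethylsilyloxy)-8,9-(isopropylidenedioxy)longipin-2-en-1-one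
Conditions: Me2C(OMe)2, PPTS (cat.), CH2Cl2, rt
Reagents that add atoms: 2,2-dimethoxypropane, COC(C)(C)OC
Why: Acetal formation on the cis 8,9-diol gives the five-membered acetonide, which masks O8 and O9 while O7 is exchanged.

Step 17
Reactants: 22
Product: 23 7-hydroxy-8,9-(isopropylidenedioxy)longipin-2-en-1-one
Conditions: Bu4NF, THF, rt to 45 °C; aq. NH4Cl
Reagents that add atoms: none
Why: Fluoride cleaves the hindered C7 silyl ether; the acetonide and the enone are stable to Bu4NF.

Step 18
Reactants: 23
Product: 24 7-angeloyloxy-8,9-(isopropylidenedioxy)longipin-2-en-1-one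
Conditions: angelic acid, 2,4,6-Cl3C6H2COCl, Et3N, toluene, rt; then 23, 80 °C
Reagents that add atoms: angelic acid, C/C=C(/C)C(=O)O
Why: Yamaguchi-type mixed-anhydride esterification without DMAP acylates the only free hydroxyl (C7) and is the protocol that preserves the Z geometry of angelates.

Step 19
Reactants: 24
Product: 25 7-angeloyloxy-8,9-dihydroxylongipin-2-en-1-one
Conditions: AcOH/H2O (4:1), 40 °C
Reagents that add atoms: none
Why: Mild aqueous acid hydrolyses the acetonide and leaves the angelate and the enone intact.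

Step 20
Reactants: 25
Product: 26 (4R,5S,7S,8S,9S,10R,11R)-7,8-bis(angeloyloxy)-9-hydroxylongipin-2-en-1-one (target)
Conditions: angelic acid, 2,4,6-Cl3C6H2COCl, Et3N, toluene, rt; then 25, 40 °C
Reagents that add atoms: angelic acid, C/C=C(/C)C(=O)O
Why: The same Yamaguchi-type mixed anhydride should acylate the C8 hydroxyl in preference to the C9 hydroxyl, which is flanked by quaternary C10, and the C8 ester is also the expected thermodynamic product of any acyl migration between O8 and O9.

**Compound list**

1 | (E)-3-methylpent-2-en-4-yn-1-ol | C#C/C(C)=C/CO | starting material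
2 | methacrolein | CC(=C)C=O | starting material
3 | (2E,6S)-3,7-dimethylocta-2,7-dien-4-yne-1,6-diol | OC/C=C(\C)C#C[C@@H](O)C(C)=C | intermediate
4 | (2E,6S)-6-hydroxy-3,7-dimethylocta-2,7-dien-4-ynal | O=C/C=C(\C)C#C[C@@H](O)C(C)=C | intermediate
5 | (2E,6S)-6-(tert-butyldimethylsilyloxy)-3,7-dimethylocta-2,7-dien-4-ynal | O=C/C=C(\C)C#C[C@@H](O[Si](C)(C)C(C)(C)C)C(C)=C | intermediate
6 | methyl 3-methylbut-2-enoate | COC(=O)C=C(C)C | starting material
7 | tert-butyl(1-methoxy-3-methylbuta-1,3-dienyloxy)dimethylsilane | C=C(C)C=C(OC)O[Si](C)(C)C(C)(C)C | intermediate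
8 | methyl (2E,5S,6E,10S)-10-(tert-butyldimethylsilyloxy)-5-hydroxy-3,7,11-trimethyldodeca-2,6,11-trien-8-ynoate | COC(=O)/C=C(\C)C[C@H](O)/C=C(\C)C#C[C@@H](O[Si](C)(C)C(C)(C)C)C(C)=C | intermediate
9 | methyl (2E,5S,6E,10S)-10-(tert-butyldimethylsilyloxy)-3,7,11-trimethyl-5-(triethylsilyloxy)dodeca-2,6,11-trien-8-ynoate | COC(=O)/C=C(\C)C[C@H](O[Si](CC)(CC)CC)/C=C(\C)C#C[C@@H](O[Si](C)(C)C(C)(C)C)C(C)=C | intermediate
10 | methyl (3R,5S,6E,10S)-10-(tert-butyldimethylsilyloxy)-3,7,11-trimethyl-5-(triethylsilyloxy)dodeca-6,11-dien-8-ynoate | COC(=O)C[C@H](C)C[C@H](O[Si](CC)(CC)CC)/C=C(\C)C#C[C@@H](O[Si](C)(C)C(C)(C)C)C(C)=C | intermediate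
11 | (3R,5S,6E,10S)-10-(tert-butyldimethylsilyloxy)-3,7,11-trimethyl-5-(triethylsilyloxy)dodeca-6,11-dien-8-ynoic acid | OC(=O)C[C@H](C)C[C@H](O[Si](CC)(CC)CC)/C=C(\C)C#C[C@@H](O[Si](C)(C)C(C)(C)C)C(C)=C | intermediate
12 | acid chloride of 11 | ClC(=O)C[C@H](C)C[C@H](O[Si](CC)(CC)CC)/C=C(\C)C#C[C@@H](O[Si](C)(C)C(C)(C)C)C(C)=C | intermediate
13 | alkylketene from 12 | O=C=C[C@H](C)C[C@H](O[Si](CC)(CC)CC)/C=C(\C)C#C[C@@H](O[Si](C)(C)C(C)(C)C)C(C)=C | intermediate
14 | (1R,2R,4S,5R,7R)-7-[(3S)-3-(tert-butyldimethylsilyloxy)-4-methylpent-4-en-1-ynyl]-2,7-dimethyl-4-(triethylsilyloxy)bicyclo[3.1.1]heptan-6-one; ketone carbon = future C5; ring methyl and silyloxy on the face toward the carbonyl bridge; 7-methyl syn to the three-carbon bridge | O=C1[C@H]2[C@@H](O[Si](CC)(CC)CC)C[C@@H](C)[C@@H]1[C@@]2(C)C#C[C@@H](O[Si](C)(C)C(C)(C)C)C(C)=C | intermediate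
15 | (1R,2R,4S,5R,7R)-7-[(1Z,3R)-3-(tert-butyldimethylsilyloxy)-4-methylpenta-1,4-dienyl]-2,7-dimethyl-4-(triethylsilyloxy)bicyclo[3.1.1]heptan-6-one | O=C1[C@H]2[C@@H](O[Si](CC)(CC)CC)C[C@@H](C)[C@@H]1[C@@]2(C)/C=C\[C@@H](O[Si](C)(C)C(C)(C)C)C(C)=C | intermediate
16 | 2,4,6-trimethylbenzenesulfonylhydrazone of 15 (C=N geometry not defined) | Cc1cc(C)c(c(C)c1)S(=O)(=O)NN=C1[C@H]2[C@@H](O[Si](CC)(CC)CC)C[C@@H](C)[C@@H]1[C@@]2(C)/C=C\[C@@H](O[Si](C)(C)C(C)(C)C)C(C)=C | intermediate
17 | cyclised hydrazide: 5-(2-mesitylsulfonylhydrazino)-7-(tert-butyldimethylsilyloxy)-1-(triethylsilyloxy)longipin-8-ene, nitrogen on C5 syn to the C1–C3 bridge | C=1[C@@H](O[Si](C)(C)C(C)(C)C)C(C)(C)[C@]2(NNS(=O)(=O)c4c(C)cc(C)cc4C)[C@H]3[C@@H](O[Si](CC)(CC)CC)C[C@@H](C)[C@@H]2[C@@]3(C)C=1 | intermediate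
18 | 7-(tert-butyldimethylsilyloxy)-1-(triethylsilyloxy)longipin-8-ene; C5–H syn to the C1–C3 bridge; O7 on the seven-membered-ring face syn to C4; O1 and the C3 methyl on the six-membered-ring face toward C5 | C=1[C@@H](O[Si](C)(C)C(C)(C)C)C(C)(C)[C@@H]2[C@H]3[C@@H](O[Si](CC)(CC)CC)C[C@@H](C)[C@@H]2[C@@]3(C)C=1 | intermediate
19 | 7-(tert-butyldimethylsilyloxy)longipin-8-en-1-ol (configuration as 18) | C=1[C@@H](O[Si](C)(C)C(C)(C)C)C(C)(C)[C@@H]2[C@H]3[C@@H](O)C[C@@H](C)[C@@H]2[C@@]3(C)C=1 | intermediate
20 | 7-(tert-butyldimethylsilyloxy)longipina-2,8-dien-1-one | C=1[C@@H](O[Si](C)(C)C(C)(C)C)C(C)(C)[C@@H]2[C@H]3C(=O)C=C(C)[C@@H]2[C@@]3(C)C=1 | intermediate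
21 | 7-(tert-butyldimethylsilyloxy)-8,9-dihydroxylongipin-2-en-1-one; 8-OH and 9-OH syn to C11, trans to O7 | O[C@@H]1[C@@H](O[Si](C)(C)C(C)(C)C)C(C)(C)[C@@H]2[C@H]3C(=O)C=C(C)[C@@H]2[C@@]3(C)[C@@H]1O | intermediate
22 | 7-(tert-butyldimethylsilyloxy)-8,9-(isopropylidenedioxy)longipin-2-en-1-one | CC1(C)O[C@@H]2[C@@H](O[Si](C)(C)C(C)(C)C)C(C)(C)[C@@H]3[C@H]4C(=O)C=C(C)[C@@H]3[C@@]4(C)[C@@H]2O1 | intermediate
23 | 7-hydroxy-8,9-(isopropylidenedioxy)longipin-2-en-1-one | CC1(C)O[C@@H]2[C@@H](O)C(C)(C)[C@@H]3[C@H]4C(=O)C=C(C)[C@@H]3[C@@]4(C)[C@@H]2O1 | intermediate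
24 | 7-angeloyloxy-8,9-(isopropylidenedioxy)longipin-2-en-1-one | CC1(C)O[C@@H]2[C@@H](OC(=O)/C(C)=C\C)C(C)(C)[C@@H]3[C@H]4C(=O)C=C(C)[C@@H]3[C@@]4(C)[C@@H]2O1 | intermediate
25 | 7-angeloyloxy-8,9-dihydroxylongipin-2-en-1-one | O[C@@H]1[C@@H](OC(=O)/C(C)=C\C)C(C)(C)[C@@H]2[C@H]3C(=O)C=C(C)[C@@H]2[C@@]3(C)[C@@H]1O | intermediate
26 | (4R,5S,7S,8S,9S,10R,11R)-7,8-bis(angeloyloxy)-9-hydroxylongipin-2-en-1-one | C/C=C(/C)C(=O)O[C@@H]1[C@@H](OC(=O)/C(C)=C\C)C(C)(C)[C@@H]2[C@H]3C(=O)C=C(C)[C@@H]2[C@@]3(C)[C@@H]1O | target

**Step count.** 20 steps in total; longest linear sequence 19 steps (steps 1–3 and 5–20, from 1 to 26); step 4 is a one-step branch.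

**Steps most likely to fail**

Step 12 (labelled). What may go wrong: reduction of the tertiary radical before it cyclises (plain hydrogenation of the isopropenyl group), its 3-exo closure onto C8 followed by vinyl migration, or incomplete loss of sulfinate and N2 from the hindered hydrazide. The fallback uses a known chain process with a fragmenting acceptor; it sets out from 15 and comes back at 18. Markovnikov hydrochlorination of the isopropenyl group of 15 (Co(BF4)2·6H2O with a salen-type ligand as catalyst, TsCl, PhSiH3, EtOH) should give the tertiary chloride F1. Condensation of its ketone with 1-amino-2-phenylaziridine should give the N-aziridinylimine F2. Slow addition of (Me3Si)3SiH and AIBN in benzene at 80 °C would then abstract chlorine, and the tertiary radical should add to C=N. The aziridinyl aminyl radical opens with loss of styrene and N2, and the C5 radical takes hydrogen from the silane on its only open face to give 18.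

Step 9. What may go wrong: dimerisation or oligomerisation of the alkylketene outrunning a slow cycloaddition onto an alkene that is deactivated by the allylic silyloxy group, and incomplete facial control. The fallback replaces the ketene by a more electrophilic keteniminium ion; it sets out from 11 and comes back at 14. Acid 11 would be converted (Me2C=C(Cl)NMe2, then Me2NH) into the N,N-dimethylamide F3. Tf2O and 2,4,6-collidine in refluxing 1,2-dichloroethane should give the keteniminium triflate F4, which undergoes the same bridged [2+2] cycloaddition to the cyclobutaniminium triflate F5. Aqueous NaHCO3 hydrolyses F5 to 14.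

Step 18. What may go wrong: slow acylation of the neopentylic C7 hydroxyl and Z-to-E isomerisation of the angeloyl group under forcing conditions. The fallback builds the angelate double bond after the acylation; it sets out from 23 and comes back at 24. Alcohol 23 would be esterified with the small 2-[bis(2,2,2-trifluoroethoxy)phosphoryl]propanoic acid (DCC, DMAP) to the phosphonate ester F6. A Z-selective Horner–Wadsworth–Emmons reaction of the Still–Gennari type (KHMDS, 18-crown-6, THF, −78 °C, then acetaldehyde) should then give 24.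

**Further compounds**

F1 | step 12 | tertiary chloride: 15 with the isopropenyl group converted into C(CH3)2Cl | O=C1[C@H]2[C@@H](O[Si](CC)(CC)CC)C[C@@H](C)[C@@H]1[C@@]2(C)/C=C\[C@@H](O[Si](C)(C)C(C)(C)C)C(C)(C)Cl
F2 | step 12 | N-(2-phenylaziridin-1-yl)imine of F1 | c1ccccc1C1CN1N=C2[C@H]3[C@@H](O[Si](CC)(CC)CC)C[C@@H](C)[C@@H]2[C@@]3(C)/C=C\[C@@H](O[Si](C)(C)C(C)(C)C)C(C)(C)Cl
F3 | step 9 | N,N-dimethylamide of 11 | CN(C)C(=O)C[C@H](C)C[C@H](O[Si](CC)(CC)CC)/C=C(\C)C#C[C@@H](O[Si](C)(C)C(C)(C)C)C(C)=C
F4 | step 9 | keteniminium triflate from F3 | C[N+](C)=C=C[C@H](C)C[C@H](O[Si](CC)(CC)CC)/C=C(\C)C#C[C@@H](O[Si](C)(C)C(C)(C)C)C(C)=C.[O-]S(=O)(=O)C(F)(F)F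
F5 | step 9 | cyclobutaniminium triflate (N,N-dimethyliminium of 14) | C[N+](C)=C1[C@H]2[C@@H](O[Si](CC)(CC)CC)C[C@@H](C)[C@@H]1[C@@]2(C)C#C[C@@H](O[Si](C)(C)C(C)(C)C)C(C)=C.[O-]S(=O)(=O)C(F)(F)F
F6 | step 18 | 7-O-{2-[bis(2,2,2-trifluoroethoxy)phosphoryl]propanoyl} ester of 23 | CC1(C)O[C@@H]2[C@@H](OC(=O)C(C)P(=O)(OCC(F)(F)F)OCC(F)(F)F)C(C)(C)[C@@H]3[C@H]4C(=O)C=C(C)[C@@H]3[C@@]4(C)[C@@H]2O1
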